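The plan rests on cutting the C3–C4 bond of the pyranone ring C. The methoxy-bearing C3 and the carbonyl carbon C4 sit side by side, each carrying oxygen. This is the signature of an acyloin, so both carbons are traced back to formyl carbons that a carbene catalyst joins by polarity reversal. In one operation the key step makes C3–C4, closes ring C and leaves oxygen on both carbons. Its precursor is a racemic dialdehyde in which the ether oxygen O1 already ties ring A to C2 and ring B. It combines a 2,4,6-trioxygenated benzaldehyde with an α-aryl-α-aryloxyacetaldehyde. Oxidation to the flavonol, 3-O-methylation, chelation-directed 5-O-demethylation and oxidative demethylation of ring B complete the target.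

Key step: step 5

Remark on the chemistry: the target is achiral. Every chiral intermediate is made and used as a racemate (the key-step product also as a cis/trans mixture), so the SMILES carry no stereodescriptors.

Step 1
Reactants: 1 1,2,3,5-tetramethoxybenzene; 2 ethyl glyoxylate
Product: 3 ethyl 2-hydroxy-2-(2,3,4,6-tetramethoxyphenyl)acetate (racemic)
Conditions: Yb(OTf)3 (10 mol%), 2 (2 equiv, freshly cracked from the toluene solution), CH2Cl2, 0 °C to rt
Reagents that add atoms: none
Why: Friedel–Crafts hydroxyalkylation: the Lewis-acid-activated aldehyde of 2 is attacked by one of the two equivalent free ring positions of 1 (each ortho, ortho and para to methoxy groups), a second arylation is held back by the two ortho methoxy groups of 3 and by the excess of 2, and the new benzylic stereocentre forms as a racemate because nothing chiral is present.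

Step 2
Reactants: 3 ethyl 2-hydroxy-2-(2,3,4,6-tetramethoxyphenyl)acetate; 4 2-hydroxy-4,6-dimethoxybenzaldehyde
Product: 5 ethyl 2-(2-formyl-3,5-dimethoxyphenoxy)-2-(2,3,4,6-tetramethoxyphenyl)acetate (racemic)
Conditions: PPh3 (1.5 equiv), diisopropyl azodicarboxylate (DIAD, 1.5 equiv), THF, 0 °C to rt
Reagents that add atoms: none
Why: Mitsunobu etherification: α-hydroxy esters are reliable Mitsunobu alcohols, the chelated phenol of 4 is acidic enough to protonate the betaine, the free formyl group is inert so no acetal is needed, the near-neutral medium avoids base-induced aldol closure of 5 onto its own aldehyde, and the stereocentre stays racemic whatever the share of inversion.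

Step 3
Reactants: 5 ethyl 2-(2-formyl-3,5-dimethoxyphenoxy)-2-(2,3,4,6-tetramethoxyphenyl)acetate
Product: 6 2-[2-(hydroxymethyl)-3,5-dimethoxyphenoxy]-2-(2,3,4,6-tetramethoxyphenyl)ethan-1-ol (racemic)
Conditions: LiAlH4 (1.5 equiv), THF, 0 °C; H2O/aq NaOH work-up, no acid
Reagents that add atoms: none
Why: Global hydride reduction with LiAlH4 takes the ester and the aryl aldehyde to primary alcohols in one operation, which replaces a protect–reduce–deprotect sequence, leaves the aryl ethers and the stereocentre untouched, and is worked up under basic conditions because the trialkoxybenzyl alcohol of 6 ionises in acid.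

Step 4
Reactants: 6 2-[2-(hydroxymethyl)-3,5-dimethoxyphenoxy]-2-(2,3,4,6-tetramethoxyphenyl)ethan-1-ol
Product: 7 2-[2-oxo-1-(2,3,4,6-tetramethoxyphenyl)ethoxy]-4,6-dimethoxybenzaldehyde (racemic dialdehyde)
Conditions: Dess–Martin periodinane (2.6 equiv), pyridine (6 equiv), CH2Cl2, 0 °C to rt; used at once without chromatography
Reagents that add atoms: none
Why: Double Dess–Martin oxidation: both primary alcohols are oxidised under mild buffered conditions that stop at the aldehyde stage and avoid both acid-induced ionisation of the benzylic alcohol and strong base that would enolise C2.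

Step 5
Reactants: 7 2-[2-oxo-1-(2,3,4,6-tetramethoxyphenyl)ethoxy]-4,6-dimethoxybenzaldehyde
Product: 8 3-hydroxy-5,7-dimethoxy-2-(2,3,4,6-tetramethoxyphenyl)chroman-4-one (racemic; cis/trans mixture)
Conditions: 2-(pentafluorophenyl)-6,7-dihydro-5H-pyrrolo[2,1-c][1,2,4]triazol-2-ium tetrafluoroborate (20 mol%), iPr2NEt (20 mol%), 4 Å MS, degassed THF (0.02 mol/L), Ar, 7 added over 2 h, 25 to 40 °C
Reagents that add atoms: none
Why: After addition of the free carbene to the aryl formyl carbon of 7 (future C4) and a proton shift, the resulting Breslow enaminol behaves as an acyl anion and bonds to the α-oxygenated aliphatic formyl carbon (future C3); collapse of the adduct ejects the carbene and leaves the C4 ketone beside the C3 carbinol. The closest known reaction type is the NHC-catalysed intramolecular crossed benzoin (acyloin) cyclisation, established for 2-(2-oxoalkoxy)benzaldehydes giving 3-hydroxychroman-4-ones and for tethered α-oxygenated dialdehydes. Ring C closes in the 6-exo-trig mode, since the acceptor C=O lies outside the ring being formed. The new C3 stereocentre is set only relative to C2 by the substrate, the trans (diequatorial) isomer being expected to prevail through enediol equilibration, and it needs no control because C2 and C3 both become sp2 in step 6. The step needs donor selectivity for the aryl aldehyde, because an enaminol centred on C3 could expel the ring A aryloxide from C2 (internal redox), and it needs benzoin closure to beat the 5-exo aldol of the C2 enolate and intermolecular coupling. The substrate helps because its aliphatic formyl group is the better electrophile yet is α-branched and walled in by two ortho-substituted aryl groups, the ortho alkoxy groups of ring A favour carbene adduct formation at C4, the aldol adduct has a quaternary C2 and can only revert, and the ether tether together with slow addition at high dilution, an electron-poor N-aryl carbene and only catalytic weak base supports the ring-forming mode.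

Step 6
Reactants: 8 3-hydroxy-5,7-dimethoxy-2-(2,3,4,6-tetramethoxyphenyl)chroman-4-one
Product: 10 3-hydroxy-5,7-dimethoxy-2-(2,3,4,6-tetramethoxyphenyl)-4H-chromen-4-one (flavonol), via chroman-3,4-dione 9 (not isolated)
Conditions: Cu(OAc)2·H2O (2.2 equiv), AcOH–H2O (4:1), Ar, 70 °C
Reagents that add atoms: none
Why: Copper-mediated acyloin-to-1,2-diketone oxidation: divalent copper oxidises the enediol of 8, which is common to both acyloin tautomers, by two one-electron transfers to dione 9, whose C2–H enolises at once to the aromatic 3-hydroxy-4-pyranone 10 with loss of both stereocentres, and exclusion of air avoids copper/O2 cleavage of the flavonol.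

Step 7
Reactants: 10 3-hydroxy-5,7-dimethoxy-2-(2,3,4,6-tetramethoxyphenyl)-4H-chromen-4-one
Product: 11 3,5,7-trimethoxy-2-(2,3,4,6-tetramethoxyphenyl)-4H-chromen-4-one
Conditions: MeI (1.5 equiv), K2CO3 (2 equiv), DMF, rt
Reagents that add atoms: iodomethane, CI
Why: Williamson-type O-methylation: the 3-OH is the only acidic site of 10, so its potassium salt is alkylated by MeI in an SN2 reaction.

Step 8
Reactants: 11 3,5,7-trimethoxy-2-(2,3,4,6-tetramethoxyphenyl)-4H-chromen-4-one
Product: 12 5-hydroxy-3,7-dimethoxy-2-(2,3,4,6-tetramethoxyphenyl)-4H-chromen-4-one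
Conditions: BCl3 (1.5 equiv, solution in CH2Cl2), CH2Cl2, −78 to 0 °C; then aq MeOH
Reagents that add atoms: none
Why: Chelation-directed Lewis-acid ether cleavage: BCl3 binds the C4 carbonyl and the peri 5-OMe in a six-membered chelate, chloride removes that methyl group much faster than any other, and partial loss of the crowded 3'-methyl group would be harmless because C3' becomes a quinone carbonyl in step 9.

Step 9
Reactants: 12 5-hydroxy-3,7-dimethoxy-2-(2,3,4,6-tetramethoxyphenyl)-4H-chromen-4-one
Product: 13 2-(5-hydroxy-3,7-dimethoxy-4-oxo-4H-chromen-2-yl)-3,5-dimethoxycyclohexa-2,5-diene-1,4-dione (target)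
Conditions: (NH4)2Ce(NO3)6 (2.5 equiv), MeCN–H2O (3:1), 0 °C, short contact time
Reagents that add atoms: water, O
Why: Oxidative demethylation of a 1,4-dimethoxyarene with tetravalent cerium: ring B is by far the most electron-rich arene and C3'/C6' carry its only para pair of methoxy groups, so two one-electron oxidations with addition of water at these carbons and loss of methanol give the 3',6'-quinone with the 2'- and 4'-methoxy groups in place, while the hydrogen-bonded, carbonyl-deactivated ring A phenol is much harder to oxidise.

Compound list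
1 | 1,2,3,5-tetramethoxybenzene | COc1cc(OC)c(OC)c(OC)c1 | starting material
2 | ethyl glyoxylate | CCOC(=O)C=O | starting material
3 | ethyl 2-hydroxy-2-(2,3,4,6-tetramethoxyphenyl)acetate (racemic) | CCOC(=O)C(O)c1c(OC)c(OC)c(OC)cc1OC | intermediate
4 | 2-hydroxy-4,6-dimethoxybenzaldehyde | COc1cc(O)c(C=O)c(OC)c1 | starting material
5 | ethyl 2-(2-formyl-3,5-dimethoxyphenoxy)-2-(2,3,4,6-tetramethoxyphenyl)acetate (racemic) | CCOC(=O)C(Oc1cc(OC)cc(OC)c1C=O)c1c(OC)c(OC)c(OC)cc1OC | intermediate
6 | 2-[2-(hydroxymethyl)-3,5-dimethoxyphenoxy]-2-(2,3,4,6-tetramethoxyphenyl)ethan-1-ol (racemic) | OCC(Oc1cc(OC)cc(OC)c1CO)c1c(OC)c(OC)c(OC)cc1OC | intermediate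
7 | 2-[2-oxo-1-(2,3,4,6-tetramethoxyphenyl)ethoxy]-4,6-dimethoxybenzaldehyde (racemic) | O=CC(Oc1cc(OC)cc(OC)c1C=O)c1c(OC)c(OC)c(OC)cc1OC | intermediate
8 | 3-hydroxy-5,7-dimethoxy-2-(2,3,4,6-tetramethoxyphenyl)chroman-4-one (racemic, cis/trans mixture) | COc1cc(OC)c2c(c1)OC(c1c(OC)c(OC)c(OC)cc1OC)C(O)C2=O | intermediate
9 | 5,7-dimethoxy-2-(2,3,4,6-tetramethoxyphenyl)chroman-3,4-dione (racemic, not isolated) | COc1cc(OC)c2c(c1)OC(c1c(OC)c(OC)c(OC)cc1OC)C(=O)C2=O | intermediate
10 | 3-hydroxy-5,7-dimethoxy-2-(2,3,4,6-tetramethoxyphenyl)-4H-chromen-4-one | COc1cc(OC)c2c(c1)oc(-c1c(OC)c(OC)c(OC)cc1OC)c(O)c2=O | intermediate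
11 | 3,5,7-trimethoxy-2-(2,3,4,6-tetramethoxyphenyl)-4H-chromen-4-one | COc1cc(OC)c2c(c1)oc(-c1c(OC)c(OC)c(OC)cc1OC)c(OC)c2=O | intermediate
12 | 5-hydroxy-3,7-dimethoxy-2-(2,3,4,6-tetramethoxyphenyl)-4H-chromen-4-one | COc1cc(O)c2c(c1)oc(-c1c(OC)c(OC)c(OC)cc1OC)c(OC)c2=O | intermediate
13 | 2-(5-hydroxy-3,7-dimethoxy-4-oxo-4H-chromen-2-yl)-3,5-dimethoxycyclohexa-2,5-diene-1,4-dione | COC1=CC(=O)C(c2oc3cc(OC)cc(O)c3c(=O)c2OC)=C(OC)C1=O | target

Total step count: 9
Longest linear sequence: 9 steps (1 → 3 → 5 → 6 → 7 → 8 → 10 → 11 → 12 → 13)

Steps most likely to fail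

Step 5. Several processes could take over:
- The carbene may engage the aliphatic formyl group, after which the ring A aryloxide is expelled from C2 and the O1–C2 bond is lost by internal redox.
- The C2 enolate may drain material through 5-exo aldol closure.
- Enaminol formation at the electron-rich, doubly ortho-substituted aryl aldehyde may be too slow, so that intermolecular coupling prevails.

The fallback gives up the C3–C4 closure and builds ring C through the O1–C2 bond. It sets out from 1 and comes back at 10. Vilsmeier–Haack formylation of 1 (POCl3, DMF) gives 2,3,4,6-tetramethoxybenzaldehyde F1. Claisen–Schmidt condensation of this aldehyde with commercial 1-(2-hydroxy-4,6-dimethoxyphenyl)ethanone (KOH, EtOH, rt) gives (E)-1-(2-hydroxy-4,6-dimethoxyphenyl)-3-(2,3,4,6-tetramethoxyphenyl)prop-2-en-1-one F2. Iodine-catalysed oxidative cyclisation (I2 cat., DMSO, 120 °C) gives 5,7-dimethoxy-2-(2,3,4,6-tetramethoxyphenyl)-4H-chromen-4-one F3. C3 lithiation with LDA at −78 °C, trapping with B(OMe)3 and oxidation with H2O2/AcOH then delivers flavonol 10.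

Step 2. The oxyphosphonium salt of the very electron-rich, doubly ortho-substituted mandelate may ionise and be captured by the hydrazide. Alternatively, steric shielding may stop the displacement altogether. The fallback replaces the redox condensation by a halide displacement. It sets out from 3 and comes back at 5. PBr3 in CH2Cl2 at 0 °C converts 3 into ethyl 2-bromo-2-(2,3,4,6-tetramethoxyphenyl)acetate F4. This bromide is used crude to O-alkylate 4 (K2CO3, DMF, rt, no heating, so that aldol closure to a benzofuran skeleton does not set in), which gives 5.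

Step 9. Oxidation or nitration of the phenolic ring A may compete with oxidation of ring B. Prolonged contact with the acidic medium may also hydrolyse the vinylogous ester methoxy groups of the quinone. The fallback masks the phenol during the oxidation. It sets out from 12 and comes back at 13. Acetylation (Ac2O, pyridine, rt) gives 3,7-dimethoxy-4-oxo-2-(2,3,4,6-tetramethoxyphenyl)-4H-chromen-5-yl acetate F5. Oxidation with (NH4)2Ce(NO3)6 in aqueous MeCN at 0 °C gives 2-(2,4-dimethoxy-3,6-dioxocyclohexa-1,4-dien-1-yl)-3,7-dimethoxy-4-oxo-4H-chromen-5-yl acetate F6. Acid-catalysed methanolysis (cat. HCl, MeOH, rt) then frees the 5-OH and gives 13; under these conditions any exchange at the quinone methoxy groups is degenerate.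

Further compounds
F1 | step 5 | 2,3,4,6-tetramethoxybenzaldehyde | COc1cc(OC)c(C=O)c(OC)c1OC
F2 | step 5 | (E)-1-(2-hydroxy-4,6-dimethoxyphenyl)-3-(2,3,4,6-tetramethoxyphenyl)prop-2-en-1-one | COc1cc(O)c(C(=O)/C=C/c2c(OC)c(OC)c(OC)cc2OC)c(OC)c1
F3 | step 5 | 5,7-dimethoxy-2-(2,3,4,6-tetramethoxyphenyl)-4H-chromen-4-one | COc1cc(OC)c2c(c1)oc(-c1c(OC)c(OC)c(OC)cc1OC)cc2=O
F4 | step 2 | ethyl 2-bromo-2-(2,3,4,6-tetramethoxyphenyl)acetate (racemic) | CCOC(=O)C(Br)c1c(OC)c(OC)c(OC)cc1OC
F5 | step 9 | 3,7-dimethoxy-4-oxo-2-(2,3,4,6-tetramethoxyphenyl)-4H-chromen-5-yl acetate | COc1cc(OC(C)=O)c2c(c1)oc(-c1c(OC)c(OC)c(OC)cc1OC)c(OC)c2=O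
F6 | step 9 | 2-(2,4-dimethoxy-3,6-dioxocyclohexa-1,4-dien-1-yl)-3,7-dimethoxy-4-oxo-4H-chromen-5-yl acetate | COC1=CC(=O)C(c2oc3cc(OC)cc(OC(C)=O)c3c(=O)c2OC)=C(OC)C1=O
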